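In a one-step world substrate meets reagent directly and the rate follows c(substrate) times c(reagent), so I began by asking whether the south run needed that world.

all flasks: temperature 20 °C
- south: substrate 0.19 M; reagent 0.196 M; free catalyst 0.56 mM; run made earlier
- epsilon: substrate 0.28 M; reagent 0.800 M; free catalyst 0.40 mM; time 25 h
- zeta: substrate 0.28 M; reagent 0.196 M; free catalyst 0.56 mM; time 25 h

south run (percent of the substrate charged)

| time / h | product / % | substrate / % |
|---|---|---|
| 0.417 | 2 | 100 |
| 0.833 | 5 | 95 |
| 1.33 | 8 | 92 |
| 2.50 | 16 | 87 |
| 5.00 | 28 | 69 |

(standard deviation of a reading: 2 percentage points)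

- no earlier run changes the charge of free catalyst; that part of a forecast is a guess

- which one finishes higher in amount of product, in percent of the substrate charged ("neither" within 2 percentage points) (epsilon / zeta / neither)
- amount of product at the end, in percent of the substrate charged, epsilon
- amount of product at the end, in percent of the substrate charged, zeta

The last two product readings of the south run stood in the ratio 1.75 where a straight line gives 2.00, and with a scatter of 2 percentage points I could not tell a straight line from a bending curve. But the south run held far less free catalyst than substrate, so I wagered on a catalyst kept busy at a steady pace, and I read that pace from the last reading: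

28% × 0.19 M / (5.00 h × 0.56 mM) = 19.0 h⁻¹

This is the turnover frequency, product made per hour per catalyst charged, and taking it as unchanged at another catalyst charge was my guess, since no earlier run varied that charge.

In the first instants of each new flask I expected product to climb at this frequency times the catalyst charge. Both charges of reagent stood far above both charges of catalyst, so through the middle I held the pace level, which gave by the end, as shares of the substrate charged:

epsilon: 19.0 h⁻¹ × 0.40 mM × 25 h / 0.28 M = 67.9%

zeta: 19.0 h⁻¹ × 0.56 mM × 25 h / 0.28 M = 95.0%, against a reagent ceiling of 0.196 M / 0.28 M = 70.0%

By my reckoning zeta, with reagent as the limiting reagent, came to that ceiling at 18.4 h, earlier than the end at 25 h, so I stopped its line there, while the line for epsilon went on climbing. The gap of 2.1 points lay too near the margin of 2 points for one scattered reading, so I called the flasks level.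

The forecast differed from my reckoning: it named epsilon as the higher, at 94% against 57% for zeta, and added: “The reagent and catalyst orders are untested”.

The flasks gave 69.9% for epsilon and 70.0% for zeta, so neither finished higher, and my pace had said 67.9% for epsilon.

    substrate + free catalyst ⇌ catalyst intermediate A (K = 3.71 M⁻¹, k = 0.189 M⁻¹ s⁻¹, Ea = 56.0 kJ mol⁻¹, ΔH = −17.0 kJ mol⁻¹)
    reagent + catalyst intermediate A → catalyst intermediate B (k = 7.88 M⁻¹ s⁻¹, Ea = 41.0 kJ mol⁻¹)
    catalyst intermediate B ⇌ catalyst intermediate C (K = 1.90, k = 0.0552 s⁻¹, Ea = 78.0 kJ mol⁻¹, ΔH = 22.0 kJ mol⁻¹)
    catalyst intermediate C → free catalyst + product (k = 0.0115 s⁻¹, Ea = 88.0 kJ mol⁻¹)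
    (constants at 20 °C)

In epsilon the step of substrate with free catalyst had behind it 11% of its turnover up to 25 h by 2.50 h and half by 11.8 h, while zeta's reagent stood at 0% of its charge at the end. For epsilon read at 10 h, the same turnover frequency gives 27.1%, and that flask stood at 29.6%.

(The readings were computed on assumed constants, noise included.)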